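**Plan**
Atom labels used below: C1 ketone, C2/C3 oxirane carbons (C2 bears the methyl), C4 methylene, C5, C6 acetoxy carbon; side chain C7 (=CH2), C8 (angelate carbinol), C9 to C11.
Retrosynthesis: the C8 angelate and C6 acetate come off first, then the ring bond C5–C6 is cut. O–C6–C5–C7=CH2 is a homoallylic alcohol beside the C1 ketone, the retron of an intramolecular carbonyl-ene reaction; because C2 is a quaternary oxirane carbon, the precursor is a non-enolisable epoxy α-keto aldehyde with a Z C5=C7(CH3) alkene.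
The open chain is then cut at C1–C6 (hydroxymethyl anion), at the oxirane C–O bonds (Sharpless), at C3–C4 (vinylmagnesium plus allylic chloride), and at C4–C5 and both C–CH3 bonds (carbomagnesiation of two propargylic alcohols).
Forward: C5–C11, then C4, then C1–C3, then C6; the oxirane is made on the chain (step 7), the cyclohexanone ring closes in step 11, and the two esters follow.
Stereochemistry: C8 from a Brown allylboration; C2/C3 from a catalytic Sharpless epoxidation; C5 and C6 together in the ene step by substrate control; both Z alkenes from chelation-directed anti-carbomagnesiation.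

Key step: step 11

Remark: the secondary carbinol carbon (C1) of 16 and 17 forms as a mixture of epimers, which does not matter because step 10 oxidises it to the ketone.

Step 1
Reactants: 1 3-(trimethylsilyl)prop-2-ynal
Product: 4 (S)-hex-5-en-1-yn-3-ol, via borinate ester 2 (not isolated), via silyl alkynol 3 (not isolated)
Conditions: (−)-Ipc2B(allyl), Et2O, −78 °C; then NaOH, H2O2, MeOH, 0 °C to rt
Reagents that add atoms: (−)-B-allyldiisopinocampheylborane, C=CCB([C@H]1[C@H](C)[C@H]2C[C@@H](C1)C2(C)C)[C@H]1[C@H](C)[C@H]2C[C@@H](C1)C2(C)C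
Why: Brown asymmetric allylboration through a closed chair transition state, in which the isopinocampheyl groups derived from (+)-α-pinene direct allyl to the Si face of the aldehyde and so set the (S) carbinol (the later C8), while the basic peroxide work-up in methanol cleaves both the borinate and the alkynyl–silicon bond.

Step 2
Reactants: 4 (S)-hex-5-en-1-yn-3-ol
Product: 6 (2Z,4S)-3-methylocta-2,7-diene-1,4-diol, via vinylmagnesium chelate 5 (not isolated)
Conditions: MeMgBr (3 equiv), CuI (10 mol %), THF, −10 °C to rt; then (CH2O)n, rt to 50 °C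
Reagents that add atoms: methylmagnesium bromide, C[Mg]Br; formaldehyde (from paraformaldehyde), C=O
Why: copper-catalysed anti-carbomagnesiation of a propargylic alcohol (Duboudin–Jousseaume reaction), in which the magnesium alkoxide directs methyl to the alkyne carbon next to the carbinol and magnesium to the terminal carbon, so that the five-membered chelate holds the C–Mg bond cis to the carbinol carbon and trapping with formaldehyde fixes the Z trisubstituted alkene (C4 cis to C8, methyl trans to C4) without touching the stereocentre.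

Step 3
Reactants: 6 (2Z,4S)-3-methylocta-2,7-diene-1,4-diol
Product: 7 (2Z,4S)-3,7-dimethylocta-2,6-diene-1,4-diol
Conditions: 2-methyl-2-butene/CH2Cl2, second-generation Grubbs catalyst (3 mol %), 35 °C
Reagents that add atoms: 2-methylbut-2-ene, CC=C(C)C
Why: olefin cross-metathesis exchanges the terminal methylene for the isopropylidene group of 2-methyl-2-butene, while the trisubstituted allylic alkene is too hindered to engage the ruthenium carbene and no stereocentre is involved.

Step 4
Reactants: 7 (2Z,4S)-3,7-dimethylocta-2,6-diene-1,4-diol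
Product: 9 (2Z,4S)-1-chloro-3,7-dimethylocta-2,6-dien-4-ol, via primary mesylate 8 (not isolated)
Conditions: MsCl, 2,4,6-collidine, LiCl, DMF, 0 °C
Reagents that add atoms: methanesulfonyl chloride, CS(=O)(=O)Cl (mesyl group of 8); lithium chloride, [Li+].[Cl-] (chlorine of 9)
Why: Collington–Meyers chlorination, in which the primary allylic alcohol is mesylated much faster than the hindered secondary one and chloride displaces the mesylate by SN2 at the primary carbon, leaving the alkene geometry and the carbinol untouched.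

Step 5
Reactants: 9 (2Z,4S)-1-chloro-3,7-dimethylocta-2,6-dien-4-ol
Product: 10 tert-butyl{[(2Z,4S)-1-chloro-3,7-dimethylocta-2,6-dien-4-yl]oxy}dimethylsilane
Conditions: TBSOTf, 2,6-lutidine, CH2Cl2, −78 °C
Reagents that add atoms: tert-butyldimethylsilyl trifluoromethanesulfonate, CC(C)(C)[Si](C)(C)OS(=O)(=O)C(F)(F)F
Why: silylation of a hindered secondary alcohol with a silyl triflate and a non-nucleophilic base, conditions under which the allylic chloride does not react and the chloro alcohol has no chance to close to a dihydrofuran.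

Step 6
Reactants: 10 tert-butyl{[(2Z,4S)-1-chloro-3,7-dimethylocta-2,6-dien-4-yl]oxy}dimethylsilane; 11 prop-2-yn-1-ol
Product: 13 (2Z,5Z,7S)-7-[(tert-butyldimethylsilyl)oxy]-2,6,10-trimethylundeca-2,5,9-trien-1-ol, via vinylmagnesium chelate 12 (not isolated)
Conditions: 11, MeMgBr (2.1 equiv per 11), CuI (15 mol %), THF, −10 °C to rt; then 10, −30 °C to rt
Reagents that add atoms: methylmagnesium bromide, C[Mg]Br
Why: the same Duboudin–Jousseaume carbomagnesiation of propargyl alcohol gives the cyclic vinylmagnesium species with magnesium cis to the CH2O group, and its copper-catalysed SN2 coupling with the primary allylic chloride (SN2′ is disfavoured because the γ-carbon is fully substituted) should form the C3–C4 bond with retention at both alkenes to give the 2Z,5Z skipped diene.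

Step 7
Reactants: 13 (2Z,5Z,7S)-7-[(tert-butyldimethylsilyl)oxy]-2,6,10-trimethylundeca-2,5,9-trien-1-ol
Product: 14 [(2R,3S)-3-{(2Z,4S)-4-[(tert-butyldimethylsilyl)oxy]-3,7-dimethylocta-2,6-dien-1-yl}-2-methyloxiran-2-yl]methanol
Conditions: Ti(OiPr)4, D-(−)-diethyl tartrate, t-BuOOH, 4 Å MS, CH2Cl2, −20 °C
Reagents that add atoms: tert-butyl hydroperoxide, CC(C)(C)OO
Why: Sharpless asymmetric epoxidation, in which only the alkene bearing the free allylic hydroxyl reacts, syn addition keeps C1 and C4 cis on the oxirane, and the titanium D-(−)-tartrate catalyst delivers oxygen to the face opposite to the one attacked in nerol with the L-(+)-tartrate catalyst, which sets C2 and C3 as required.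

Step 8
Reactants: 14 [(2R,3S)-3-{(2Z,4S)-4-[(tert-butyldimethylsilyl)oxy]-3,7-dimethylocta-2,6-dien-1-yl}-2-methyloxiran-2-yl]methanol
Product: 15 (2S,3S)-3-{(2Z,4S)-4-[(tert-butyldimethylsilyl)oxy]-3,7-dimethylocta-2,6-dien-1-yl}-2-methyloxirane-2-carbaldehyde
Conditions: Dess–Martin periodinane, pyridine, CH2Cl2, 0 °C to rt
Reagents that add atoms: none
Why: Dess–Martin oxidation of a primary epoxy alcohol under buffered conditions, giving an aldehyde that has no α-hydrogen and so cannot epimerise.

Step 9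
Reactants: 15 (2S,3S)-3-{(2Z,4S)-4-[(tert-butyldimethylsilyl)oxy]-3,7-dimethylocta-2,6-dien-1-yl}-2-methyloxirane-2-carbaldehyde
Product: 17 1-[(2R,3S)-3-{(2Z,4S)-4-[(tert-butyldimethylsilyl)oxy]-3,7-dimethylocta-2,6-dien-1-yl}-2-methyloxiran-2-yl]ethane-1,2-diol, via silyl carbinol 16 (not isolated)
Conditions: (i-PrO)Me2SiCH2MgCl, THF, −78 to 0 °C; then KF, KHCO3, H2O2, THF/MeOH, rt
Reagents that add atoms: [(isopropoxydimethylsilyl)methyl]magnesium chloride, CC(C)O[Si](C)(C)C[Mg]Cl; hydrogen peroxide, OO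
Why: Tamao hydroxymethylation, in which the (alkoxysilyl)methyl Grignard reagent adds to the aldehyde and Tamao–Fleming oxidation of the C–Si bond supplies C6 as a primary alcohol, the new carbinol being formed without control because it is oxidised in the next step.

Step 10
Reactants: 17 1-[(2R,3S)-3-{(2Z,4S)-4-[(tert-butyldimethylsilyl)oxy]-3,7-dimethylocta-2,6-dien-1-yl}-2-methyloxiran-2-yl]ethane-1,2-diol
Product: 18 2-[(2S,3S)-3-{(2Z,4S)-4-[(tert-butyldimethylsilyl)oxy]-3,7-dimethylocta-2,6-dien-1-yl}-2-methyloxiran-2-yl]-2-oxoacetaldehyde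
Conditions: (COCl)2, DMSO, CH2Cl2, −78 °C; Et3N, −78 to −20 °C; used at once
Reagents that add atoms: none
Why: Swern oxidation converts both hydroxyl groups of a 1,2-diol to carbonyls without C–C cleavage, and the resulting α-keto aldehyde cannot enolise because C2 is quaternary.

Step 11
Reactants: 18 2-[(2S,3S)-3-{(2Z,4S)-4-[(tert-butyldimethylsilyl)oxy]-3,7-dimethylocta-2,6-dien-1-yl}-2-methyloxiran-2-yl]-2-oxoacetaldehyde
Product: 19 (1S,3S,4S,6S)-4-{(3S)-3-[(tert-butyldimethylsilyl)oxy]-6-methylhepta-1,5-dien-2-yl}-3-hydroxy-1-methyl-7-oxabicyclo[4.1.0]heptan-2-one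
Conditions: ZnBr2 (1.2 equiv), 4 Å MS, CH2Cl2, −40 to 0 °C
Reagents that add atoms: none
Why: ZnBr2 binds both carbonyl oxygens of 18, which locks the glyoxal s-cis and activates the aldehyde; the C5=C7 alkene then adds through C5 to the aldehyde carbon C6 while a hydrogen of the C7 methyl group passes to the aldehyde oxygen in a concerted, asynchronous six-centre ene transition state, forming the C5–C6 bond, the C6 carbinol and the C7=CH2 group together. The closest known reaction type is the Lewis acid promoted intramolecular carbonyl-ene cyclisation of the citronellal to isopulegol class, together with the ene reactions of chelated glyoxylates. The cyclohexanone ring closes in a 6-exo-trig mode at the aldehyde through a chair-like array that the cis-fused oxirane flattens to a half-chair (C1 to C4 coplanar). C6 is controlled by the chelate, which keeps the aldehyde oxygen in the plane of the C1 carbonyl and hence pseudo-equatorial; C5 by the equatorial alkene, which gives the trans 5,6 pair; and their sense relative to the oxirane by the half-chair with C6 on the oxirane-oxygen face and C5 on the C2-methyl face, since the alternative presses the axial C6–H against the C2 methyl group. The step needs hydrogen transfer from the methyl group and not from C8–H, closure to the six- and not the ten-membered ring, and an intact oxirane: the Z geometry places the methyl group trans to C4 under the free lone pair of the chelated aldehyde oxygen, the prenyl alkene cannot reach, and the oxirane carbon C2 is alpha to the ketone (deactivated towards ionisation) and quaternary (no enolisation).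

Step 12
Reactants: 19 (1S,3S,4S,6S)-4-{(3S)-3-[(tert-butyldimethylsilyl)oxy]-6-methylhepta-1,5-dien-2-yl}-3-hydroxy-1-methyl-7-oxabicyclo[4.1.0]heptan-2-one
Product: 20 (1S,3S,4S,6S)-4-{(3S)-3-[(tert-butyldimethylsilyl)oxy]-6-methylhepta-1,5-dien-2-yl}-1-methyl-2-oxo-7-oxabicyclo[4.1.0]heptan-3-yl acetate
Conditions: Ac2O, pyridine, DMAP (cat.), CH2Cl2, 0 °C
Reagents that add atoms: acetic anhydride, CC(=O)OC(C)=O
Why: acylation of the secondary α-hydroxy ketone under nucleophilic catalysis, the trans diequatorial C6 configuration also being the thermodynamically preferred one should any enolisation occur.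

Step 13
Reactants: 20 (1S,3S,4S,6S)-4-{(3S)-3-[(tert-butyldimethylsilyl)oxy]-6-methylhepta-1,5-dien-2-yl}-1-methyl-2-oxo-7-oxabicyclo[4.1.0]heptan-3-yl acetate
Product: 21 (1S,3S,4S,6S)-4-[(3S)-3-hydroxy-6-methylhepta-1,5-dien-2-yl]-1-methyl-2-oxo-7-oxabicyclo[4.1.0]heptan-3-yl acetate
Conditions: HF·pyridine, pyridine, THF, 0 °C to rt
Reagents that add atoms: none
Why: fluoride cleavage of the silyl ether under buffered, non-basic conditions, which should leave the acetate, the epoxy ketone and the acidic C6–H untouched.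

Step 14
Reactants: 21 (1S,3S,4S,6S)-4-[(3S)-3-hydroxy-6-methylhepta-1,5-dien-2-yl]-1-methyl-2-oxo-7-oxabicyclo[4.1.0]heptan-3-yl acetate; 22 angelic acid
Product: 24 (1S,3S,4S,6S)-1-methyl-4-[(3S)-6-methyl-3-{[(2Z)-2-methylbut-2-enoyl]oxy}hepta-1,5-dien-2-yl]-2-oxo-7-oxabicyclo[4.1.0]heptan-3-yl acetate, via mixed anhydride 23 (not isolated)
Conditions: 22, 2,4,6-trichlorobenzoyl chloride, Et3N, toluene, rt; then 21, 75 °C
Reagents that add atoms: 2,4,6-trichlorobenzoyl chloride, O=C(Cl)c1c(Cl)cc(Cl)cc1Cl (aroyl group of 23 only)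
Why: Yamaguchi-type esterification through the mixed anhydride, in which the alcohol attacks the unhindered angeloyl carbonyl and the absence of a nucleophilic catalyst suppresses isomerisation of angelate to tiglate, the C8 configuration being retained because its C–O bond is not broken.

**Compound list**
1 | 3-(trimethylsilyl)prop-2-ynal | C[Si](C)(C)C#CC=O | starting material
2 | (3S)-1-(trimethylsilyl)hex-5-en-1-yn-3-yl bis(isopinocampheyl)borinate | C=CC[C@H](OB([C@H]1[C@H](C)[C@H]2C[C@@H](C1)C2(C)C)[C@H]1[C@H](C)[C@H]2C[C@@H](C1)C2(C)C)C#C[Si](C)(C)C | intermediate (not isolated)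
3 | (S)-1-(trimethylsilyl)hex-5-en-1-yn-3-ol | C[Si](C)(C)C#C[C@@H](O)CC=C | intermediate (not isolated)
4 | (S)-hex-5-en-1-yn-3-ol | C#C[C@@H](O)CC=C | intermediate
5 | (5S)-4-methyl-5-(prop-2-en-1-yl)-2,5-dihydro-1,2-oxamagnesole (cyclic alkoxy vinylmagnesium species) | C=CC[C@@H]1O[Mg]C=C1C | intermediate (not isolated)
6 | (2Z,4S)-3-methylocta-2,7-diene-1,4-diol | OC/C=C(/C)[C@@H](O)CC=C | intermediate
7 | (2Z,4S)-3,7-dimethylocta-2,6-diene-1,4-diol | OC/C=C(/C)[C@@H](O)CC=C(C)C | intermediate
8 | (2Z,4S)-4-hydroxy-3,7-dimethylocta-2,6-dien-1-yl methanesulfonate | CS(=O)(=O)OC/C=C(/C)[C@@H](O)CC=C(C)C | intermediate (not isolated)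
9 | (2Z,4S)-1-chloro-3,7-dimethylocta-2,6-dien-4-ol | ClC/C=C(/C)[C@@H](O)CC=C(C)C | intermediate
10 | tert-butyl{[(2Z,4S)-1-chloro-3,7-dimethylocta-2,6-dien-4-yl]oxy}dimethylsilane | ClC/C=C(/C)[C@@H](O[Si](C)(C)C(C)(C)C)CC=C(C)C | intermediate
11 | prop-2-yn-1-ol | C#CCO | starting material
12 | 4-methyl-2,5-dihydro-1,2-oxamagnesole (cyclic alkoxy vinylmagnesium species) | CC1=C[Mg]OC1 | intermediate (not isolated)
13 | (2Z,5Z,7S)-7-[(tert-butyldimethylsilyl)oxy]-2,6,10-trimethylundeca-2,5,9-trien-1-ol | OC/C(C)=C\C/C=C(/C)[C@@H](O[Si](C)(C)C(C)(C)C)CC=C(C)C | intermediate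
14 | [(2R,3S)-3-{(2Z,4S)-4-[(tert-butyldimethylsilyl)oxy]-3,7-dimethylocta-2,6-dien-1-yl}-2-methyloxiran-2-yl]methanol | OC[C@@]1(C)O[C@H]1C/C=C(/C)[C@@H](O[Si](C)(C)C(C)(C)C)CC=C(C)C | intermediate
15 | (2S,3S)-3-{(2Z,4S)-4-[(tert-butyldimethylsilyl)oxy]-3,7-dimethylocta-2,6-dien-1-yl}-2-methyloxirane-2-carbaldehyde | O=C[C@@]1(C)O[C@H]1C/C=C(/C)[C@@H](O[Si](C)(C)C(C)(C)C)CC=C(C)C | intermediate
16 | 1-[(2R,3S)-3-{(2Z,4S)-4-[(tert-butyldimethylsilyl)oxy]-3,7-dimethylocta-2,6-dien-1-yl}-2-methyloxiran-2-yl]-2-[isopropoxy(dimethyl)silyl]ethan-1-ol (both carbinol epimers) | CC(C)O[Si](C)(C)CC(O)[C@@]1(C)O[C@H]1C/C=C(/C)[C@@H](O[Si](C)(C)C(C)(C)C)CC=C(C)C | intermediate (not isolated)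
17 | 1-[(2R,3S)-3-{(2Z,4S)-4-[(tert-butyldimethylsilyl)oxy]-3,7-dimethylocta-2,6-dien-1-yl}-2-methyloxiran-2-yl]ethane-1,2-diol (both carbinol epimers) | OCC(O)[C@@]1(C)O[C@H]1C/C=C(/C)[C@@H](O[Si](C)(C)C(C)(C)C)CC=C(C)C | intermediate
18 | 2-[(2S,3S)-3-{(2Z,4S)-4-[(tert-butyldimethylsilyl)oxy]-3,7-dimethylocta-2,6-dien-1-yl}-2-methyloxiran-2-yl]-2-oxoacetaldehyde | O=CC(=O)[C@@]1(C)O[C@H]1C/C=C(/C)[C@@H](O[Si](C)(C)C(C)(C)C)CC=C(C)C | intermediate
19 | (1S,3S,4S,6S)-4-{(3S)-3-[(tert-butyldimethylsilyl)oxy]-6-methylhepta-1,5-dien-2-yl}-3-hydroxy-1-methyl-7-oxabicyclo[4.1.0]heptan-2-one | C=C([C@H](CC=C(C)C)O[Si](C)(C)C(C)(C)C)[C@@H]1C[C@@H]2O[C@]2(C)C(=O)[C@H]1O | intermediate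
20 | (1S,3S,4S,6S)-4-{(3S)-3-[(tert-butyldimethylsilyl)oxy]-6-methylhepta-1,5-dien-2-yl}-1-methyl-2-oxo-7-oxabicyclo[4.1.0]heptan-3-yl acetate | C=C([C@H](CC=C(C)C)O[Si](C)(C)C(C)(C)C)[C@@H]1C[C@@H]2O[C@]2(C)C(=O)[C@H]1OC(C)=O | intermediate
21 | (1S,3S,4S,6S)-4-[(3S)-3-hydroxy-6-methylhepta-1,5-dien-2-yl]-1-methyl-2-oxo-7-oxabicyclo[4.1.0]heptan-3-yl acetate | C=C([C@H](CC=C(C)C)O)[C@@H]1C[C@@H]2O[C@]2(C)C(=O)[C@H]1OC(C)=O | intermediate
22 | angelic acid, (2Z)-2-methylbut-2-enoic acid | C/C=C(/C)C(=O)O | starting material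
23 | (2Z)-2-methylbut-2-enoic 2,4,6-trichlorobenzoic anhydride | C/C=C(/C)C(=O)OC(=O)c1c(Cl)cc(Cl)cc1Cl | intermediate (not isolated)
24 | (1S,3S,4S,6S)-1-methyl-4-[(3S)-6-methyl-3-{[(2Z)-2-methylbut-2-enoyl]oxy}hepta-1,5-dien-2-yl]-2-oxo-7-oxabicyclo[4.1.0]heptan-3-yl acetate | C=C([C@H](CC=C(C)C)OC(=O)/C(C)=C\C)[C@@H]1C[C@@H]2O[C@]2(C)C(=O)[C@H]1OC(C)=O | target

Total steps: 14. Longest linear sequence: 14 steps (1 to 24).

**Steps most likely to fail**

Step 11. The facial selectivity may be poor: the oxirane may not separate the two half-chair transition states well enough, or the C8 silyl ether may oppose it. The Lewis acid may also open the oxirane, or a stepwise Prins-type course may lose the wrong proton. The fallback takes the oxirane out of the ring closure and relays it afterwards from the ring stereocentres; it sets out from 13 and comes back at 20. MnO2 oxidation of 13 should give the trienal F1. The Grignard reagent of step 9 adds to it to give the silyl carbinol F2, which is oxidised in the same flask (KF, KHCO3, H2O2) to the triene diol F3, and Swern oxidation gives the dienoyl glyoxal F4. ZnBr2 then closes the same C5–C6 bond through a cyclohexenone half-chair to the hydroxy enone F5; the facial sense now rests on allylic 1,3-strain from the C8 silyl ether, reinforced if needed by Cu(OTf)2 with a chiral bis(oxazoline) ligand. Acetylation gives the acetoxy enone F6. Luche reduction (NaBH4, CeCl3, MeOH, −78 °C) should give the allylic alcohol F7 with the hydroxyl cis to the side chain, as in carvone to cis-carveol. VO(acac)2/t-BuOOH epoxidises syn to that hydroxyl to give the epoxy alcohol F8, and Dess–Martin oxidation of F8 gives 20.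

Step 10. The double oxidation may cleave the diol C–C bond or stop at a hydroxy carbonyl stage, and the glyoxal may hydrate or oligomerise during work-up. The fallback reaches the same glyoxal without a diol and without water; it sets out from 14 and comes back at 18, replacing steps 8 to 10. Oxidation of 14 with TEMPO/PhI(OAc)2 in aqueous MeCN should give the glycidic acid F9. Isobutyl chloroformate and N-methylmorpholine convert it into the mixed carbonic anhydride F10, and diazomethane into the epoxy diazoketone F11. One equivalent of dimethyldioxirane in acetone at −78 °C then transfers oxygen to the diazo carbon with loss of nitrogen, a reaction expected to outrun epoxidation of the trisubstituted alkenes, and gives 18.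

Step 6. The copper-catalysed coupling may scramble the alkene geometry through allylcopper intermediates, attack in the SN2′ sense, or transfer methyl from residual Grignard reagent. The fallback separates metalation from coupling; it sets out from 11 and 10 and comes back at 13. The vinylmagnesium species 12 is quenched with Bu3SnCl to give (2Z)-2-methyl-3-(tributylstannyl)prop-2-en-1-ol F12, which is isolated. A Stille coupling of F12 with 10 (Pd2(dba)3, tri(2-furyl)phosphine, NMP, rt) should then give 13: oxidative addition of zerovalent palladium to the allylic chloride and transmetalation keep both alkene geometries, and the bond forms at the less hindered allyl terminus.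

**Further compounds**
F1 | step 11 | (2Z,5Z,7S)-7-[(tert-butyldimethylsilyl)oxy]-2,6,10-trimethylundeca-2,5,9-trienal | O=C/C(C)=C\C/C=C(/C)[C@@H](O[Si](C)(C)C(C)(C)C)CC=C(C)C
F2 | step 11 | (3Z,6Z,8S)-8-[(tert-butyldimethylsilyl)oxy]-1-[isopropoxy(dimethyl)silyl]-3,7,11-trimethyldodeca-3,6,10-trien-2-ol | CC(C)O[Si](C)(C)CC(O)/C(C)=C\C/C=C(/C)[C@@H](O[Si](C)(C)C(C)(C)C)CC=C(C)C
F3 | step 11 | (3Z,6Z,8S)-8-[(tert-butyldimethylsilyl)oxy]-3,7,11-trimethyldodeca-3,6,10-triene-1,2-diol | OCC(O)/C(C)=C\C/C=C(/C)[C@@H](O[Si](C)(C)C(C)(C)C)CC=C(C)C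
F4 | step 11 | (3Z,6Z,8S)-8-[(tert-butyldimethylsilyl)oxy]-3,7,11-trimethyl-2-oxododeca-3,6,10-trienal | O=CC(=O)/C(C)=C\C/C=C(/C)[C@@H](O[Si](C)(C)C(C)(C)C)CC=C(C)C
F5 | step 11 | (5S,6S)-5-{(3S)-3-[(tert-butyldimethylsilyl)oxy]-6-methylhepta-1,5-dien-2-yl}-6-hydroxy-2-methylcyclohex-2-en-1-one | C=C([C@H](CC=C(C)C)O[Si](C)(C)C(C)(C)C)[C@@H]1CC=C(C)C(=O)[C@H]1O
F6 | step 11 | (1S,6S)-6-{(3S)-3-[(tert-butyldimethylsilyl)oxy]-6-methylhepta-1,5-dien-2-yl}-3-methyl-2-oxocyclohex-3-en-1-yl acetate | C=C([C@H](CC=C(C)C)O[Si](C)(C)C(C)(C)C)[C@@H]1CC=C(C)C(=O)[C@H]1OC(C)=O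
F7 | step 11 | (1S,2S,6S)-6-{(3S)-3-[(tert-butyldimethylsilyl)oxy]-6-methylhepta-1,5-dien-2-yl}-2-hydroxy-3-methylcyclohex-3-en-1-yl acetate (hydroxyl cis to the side chain) | C=C([C@H](CC=C(C)C)O[Si](C)(C)C(C)(C)C)[C@@H]1CC=C(C)[C@H](O)[C@H]1OC(C)=O
F8 | step 11 | (1R,2R,3S,4S,6S)-4-{(3S)-3-[(tert-butyldimethylsilyl)oxy]-6-methylhepta-1,5-dien-2-yl}-2-hydroxy-1-methyl-7-oxabicyclo[4.1.0]heptan-3-yl acetate (oxirane cis to the hydroxyl) | C=C([C@H](CC=C(C)C)O[Si](C)(C)C(C)(C)C)[C@@H]1C[C@@H]2O[C@]2(C)[C@H](O)[C@H]1OC(C)=O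
F9 | step 10 | (2S,3S)-3-{(2Z,4S)-4-[(tert-butyldimethylsilyl)oxy]-3,7-dimethylocta-2,6-dien-1-yl}-2-methyloxirane-2-carboxylic acid | OC(=O)[C@@]1(C)O[C@H]1C/C=C(/C)[C@@H](O[Si](C)(C)C(C)(C)C)CC=C(C)C
F10 | step 10 | mixed anhydride of F9 with isobutyl hydrogen carbonate | CC(C)COC(=O)OC(=O)[C@@]1(C)O[C@H]1C/C=C(/C)[C@@H](O[Si](C)(C)C(C)(C)C)CC=C(C)C
F11 | step 10 | 2-diazo-1-[(2S,3S)-3-{(2Z,4S)-4-[(tert-butyldimethylsilyl)oxy]-3,7-dimethylocta-2,6-dien-1-yl}-2-methyloxiran-2-yl]ethan-1-one | [N-]=[N+]=CC(=O)[C@@]1(C)O[C@H]1C/C=C(/C)[C@@H](O[Si](C)(C)C(C)(C)C)CC=C(C)C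
F12 | step 6 | (2Z)-2-methyl-3-(tributylstannyl)prop-2-en-1-ol | CCCC[Sn](CCCC)(CCCC)/C=C(/C)CO
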